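**Retrosynthetic overview**
1. Target 29 ⇒ triol 27 (primary-selective stearoylation) ⇒ ketone 24 (isopropenyl addition, then oxidative 1,3-transposition to the (Z)-enal) ⇒ nitro compound 22 (Nef).
2. 22 ⇒ vinylcyclohexane 20 + vinyl iodide 8 (hydroboration, then B-alkyl Suzuki coupling makes the CH2–CH= bond of the side chain).
3. 8 ⇒ geranylacetone 1 (proline-catalysed α-aminoxylation sets the side-chain carbinol; methyl ketone → alkyne → carboalumination/iodination).
4. 20 ⇒ aldol 18: the only ring (the cyclohexane) is closed by nitro-Michael addition to butenone followed by an amine-catalysed enolexo aldol that forms the quaternary-carbon/carbinol bond.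
5. 18 ⇒ γ-nitroaldehyde 15 ⇒ propanal + nitroalkene 13 (diarylprolinol silyl ether-catalysed Michael addition sets the first stereocentre).

Assumption: (E)-geranylacetone, 4-[(tert-butyldimethylsilyl)oxy]butanal and all reagents named are taken as commercially available.

**Step 1**
Reactants: 1 (5E)-6,10-dimethylundeca-5,9-dien-2-one (geranylacetone)
Product: 3 (3R,5E)-3-hydroxy-6,10-dimethylundeca-5,9-dien-2-one, via aminooxy ketone 2 (not isolated)
Conditions: 1 (2 equiv), PhNO (slow addition), L-proline (20 mol %), DMSO, 0 °C; then CuSO4·5H2O (30 mol %), MeOH, 0 °C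
Reagents that add atoms: nitrosobenzene (O=Nc1ccccc1)
Why: Proline-catalysed α-aminoxylation (O-selective nitroso aldol): the more substituted (E)-enamine attacks the nitroso oxygen on the face fixed by the carboxylic acid hydrogen bond, so L-proline gives the (R)-carbinol, and the N–O bond is cleaved in the same pot.

**Step 2**
Reactants: 3 (3R,5E)-3-hydroxy-6,10-dimethylundeca-5,9-dien-2-one
Product: 4 (3R,5E)-3-[(tert-butyldimethylsilyl)oxy]-6,10-dimethylundeca-5,9-dien-2-one
Conditions: TBSCl, imidazole, DMF, 25 °C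
Reagents that add atoms: tert-butyldimethylsilyl chloride (CC(C)(C)[Si](C)(C)Cl)
Why: Standard silyl ether formation protects the carbinol for the strong-base, organoaluminium, Grignard and chromium steps that follow.

**Step 3**
Reactants: 4 (3R,5E)-3-[(tert-butyldimethylsilyl)oxy]-6,10-dimethylundeca-5,9-dien-2-one
Product: 6 (3R,5E)-3-[(tert-butyldimethylsilyl)oxy]-6,10-dimethylundeca-5,9-dien-1-yne, via enol phosphate 5 (not isolated)
Conditions: LiN(iPr)2 (1.1 equiv), THF, −78 °C; ClP(O)(OEt)2; then LiN(iPr)2 (2.3 equiv), −78 °C → 25 °C; NH4Cl (aq)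
Reagents that add atoms: none
Why: Negishi methyl ketone-to-alkyne conversion (kinetic enolisation on the methyl side, O-phosphorylation, then base-induced elimination of the enol phosphate), which leaves the silyloxy stereocentre untouched as long as enolisation stays on the methyl group.

**Step 4**
Reactants: 6 (3R,5E)-3-[(tert-butyldimethylsilyl)oxy]-6,10-dimethylundeca-5,9-dien-1-yne
Product: 8 (1E,3R,5E)-3-[(tert-butyldimethylsilyl)oxy]-1-iodo-2,6,10-trimethylundeca-1,5,9-triene, via alkenylalane 7 (not isolated)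
Conditions: AlMe3 (3 equiv), Cp2ZrCl2 (0.5 equiv), CH2Cl2, 0 → 25 °C; then I2, THF, −30 °C
Reagents that add atoms: trimethylaluminium (C[Al](C)C); iodine (II)
Why: Negishi zirconium-catalysed carboalumination adds methyl and aluminium syn across the terminal alkyne (methyl to the internal carbon), and iodinolysis with retention gives the (E)-trisubstituted vinyl iodide.

**Step 5**
Reactants: 9 4-[(tert-butyldimethylsilyl)oxy]butanal; 10 nitromethane
Product: 13 tert-butyldimethylsilyl (4E)-5-nitropent-4-en-1-yl ether, via nitro alcohol 11 (not isolated), via nitro mesylate 12 (not isolated)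
Conditions: MeNO2 (5 equiv), KOtBu (5 mol %), THF/tBuOH, 0 °C; then MsCl, Et3N, CH2Cl2, −10 °C
Reagents that add atoms: none
Why: Henry addition followed by mesylation and base-induced elimination gives the conjugated (E)-nitroalkene, the thermodynamically favoured isomer.

**Step 6**
Reactants: 13 tert-butyldimethylsilyl (4E)-5-nitropent-4-en-1-yl ether; 14 propanal
Product: 15 (2R,3R)-6-[(tert-butyldimethylsilyl)oxy]-2-methyl-3-(nitromethyl)hexanal
Conditions: 14 (2 equiv), (S)-2-[diphenyl(trimethylsilyloxy)methyl]pyrrolidine (5 mol %), 4-nitrophenol (10 mol %), toluene, 0 → 25 °C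
Reagents that add atoms: none
Why: Enamine-catalysed Michael addition of an aldehyde to a nitroalkene (Hayashi–Jørgensen catalyst): the (E)-anti enamine attacks the nitroalkene on the face away from the diphenyl(silyloxy)methyl group, setting the nitromethyl-bearing carbon as (R) (the first stereocentre) and the syn methyl centre, which is erased later.

**Step 7**
Reactants: 15 (2R,3R)-6-[(tert-butyldimethylsilyl)oxy]-2-methyl-3-(nitromethyl)hexanal; 16 but-3-en-2-one
Product: 18 (1R,2S,5R,6R)-6-{3-[(tert-butyldimethylsilyl)oxy]propyl}-2-hydroxy-1,2-dimethyl-5-nitrocyclohexane-1-carbaldehyde, via keto aldehyde 17 (not isolated)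
Conditions: 16 (1.1 equiv), Et3N (10 mol %), CH2Cl2, 0 °C; evaporate; then 4-methoxybenzylamine (20 mol %), N,N'-bis[3,5-bis(trifluoromethyl)phenyl]thiourea (20 mol %), PhCO2H (20 mol %), toluene, 25 °C
Reagents that add atoms: none
Why: Proposed new method: after the known base-catalysed nitro-Michael addition to 16, the primary amine condenses with the aldehyde of 17 in preference to the methyl ketone, and the N–H enamine of this α-branched aldehyde adds to the thiourea/acid-activated ketone in a 6-enolexo aldol through a chair transition state (silyloxypropyl and nitro groups equatorial, enamine carbon pseudo-equatorial to minimise allylic strain, ketone methyl equatorial and oxygen axial), so the new quaternary carbon carries its methyl cis to the propyl chain and the tertiary hydroxyl cis to the formyl group, and the product, having no α-hydrogen, cannot dehydrate; the closest known reactions are the proline-catalysed 6-enolexo aldolisation of 1,7-dicarbonyl compounds and primary-amine enamine catalysis of α-branched aldehydes, neither shown for an α-branched aldehyde closing onto an unactivated ketone to give two adjacent fully substituted carbons.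

**Step 8**
Reactants: 18 (1R,2S,5R,6R)-6-{3-[(tert-butyldimethylsilyl)oxy]propyl}-2-hydroxy-1,2-dimethyl-5-nitrocyclohexane-1-carbaldehyde
Product: 19 (1R,2S,5R,6R)-6-{3-[(tert-butyldimethylsilyl)oxy]propyl}-1,2-dimethyl-5-nitro-2-[(triethylsilyl)oxy]cyclohexane-1-carbaldehyde
Conditions: TESOTf, 2,6-lutidine, CH2Cl2, −78 → 0 °C; NaHCO3 (aq)
Reagents that add atoms: triethylsilyl trifluoromethanesulfonate (CC[Si](CC)(CC)OS(=O)(=O)C(F)(F)F)
Why: Silylation of the hindered tertiary alcohol blocks retro-aldol cleavage of the β-hydroxy aldehyde under the basic conditions that follow (any silyl nitronate formed reverts on aqueous work-up).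

**Step 9**
Reactants: 19 (1R,2S,5R,6R)-6-{3-[(tert-butyldimethylsilyl)oxy]propyl}-1,2-dimethyl-5-nitro-2-[(triethylsilyl)oxy]cyclohexane-1-carbaldehyde
Product: 20 tert-butyl(3-{(1R,2R,3S,6R)-2-ethenyl-2,3-dimethyl-6-nitro-3-[(triethylsilyl)oxy]cyclohexyl}propoxy)dimethylsilane
Conditions: Ph3PCH3Br (3.5 equiv), KN(SiMe3)2 (3.3 equiv), THF, 0 °C; add 19, −78 → 40 °C; AcOH/NH4Cl (aq)
Reagents that add atoms: methyltriphenylphosphonium bromide (C[P+](c1ccccc1)(c1ccccc1)c1ccccc1.[Br-])
Why: Wittig methylenation of a non-enolisable neopentyl aldehyde; excess ylide also deprotonates the nitro group, which survives as the inert nitronate and is re-protonated on buffered work-up (the nitro-bearing centre is lost later, so its configuration does not matter).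

**Step 10**
Reactants: 20 tert-butyl(3-{(1R,2R,3S,6R)-2-ethenyl-2,3-dimethyl-6-nitro-3-[(triethylsilyl)oxy]cyclohexyl}propoxy)dimethylsilane; 8 (1E,3R,5E)-3-[(tert-butyldimethylsilyl)oxy]-1-iodo-2,6,10-trimethylundeca-1,5,9-triene
Product: 22 tert-butyl{[(3E,5R,7E)-1-{(1R,2S,5R,6R)-6-{3-[(tert-butyldimethylsilyl)oxy]propyl}-1,2-dimethyl-5-nitro-2-[(triethylsilyl)oxy]cyclohexyl}-4,8,12-trimethyltrideca-3,7,11-trien-5-yl]oxy}dimethylsilane, via B-alkyl-9-BBN borane 21 (not isolated)
Conditions: 9-BBN (2 equiv), THF, 0 → 25 °C; H2O; then 8 (1.1 equiv), Pd(dppf)Cl2 (5 mol %), AsPh3 (10 mol %), Cs2CO3 (3 equiv), DMF, 25 °C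
Reagents that add atoms: none
Why: Anti-Markovnikov hydroboration of the only alkene in 20 (the nitro group is inert to 9-BBN) followed by B-alkyl Suzuki–Miyaura coupling, which retains the (E)-geometry of the vinyl iodide and brings in the already set (R)-carbinol.

**Step 11**
Reactants: 22 tert-butyl{[(3E,5R,7E)-1-{(1R,2S,5R,6R)-6-{3-[(tert-butyldimethylsilyl)oxy]propyl}-1,2-dimethyl-5-nitro-2-[(triethylsilyl)oxy]cyclohexyl}-4,8,12-trimethyltrideca-3,7,11-trien-5-yl]oxy}dimethylsilane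
Product: 24 (2R,3R,4S)-2-{3-[(tert-butyldimethylsilyl)oxy]propyl}-3-[(3E,5R,7E)-5-[(tert-butyldimethylsilyl)oxy]-4,8,12-trimethyltrideca-3,7,11-trien-1-yl]-3,4-dimethyl-4-[(triethylsilyl)oxy]cyclohexan-1-one, via sodium nitronate 23 (not isolated)
Conditions: NaOMe (1.5 equiv), MeOH, 0 °C; then TiCl3 (6 equiv, aq), NH4OAc buffer (pH 5–6), THF/H2O, 0 → 25 °C
Reagents that add atoms: water (O)
Why: Reductive Nef reaction (McMurry variant): trivalent titanium reduces the nitronate to the imine, which hydrolyses to the ketone under near-neutral conditions that spare the trisubstituted alkenes and silyl ethers, and the adjacent CH stereocentre stays in its more stable equatorial arrangement.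

**Step 12**
Reactants: 24 (2R,3R,4S)-2-{3-[(tert-butyldimethylsilyl)oxy]propyl}-3-[(3E,5R,7E)-5-[(tert-butyldimethylsilyl)oxy]-4,8,12-trimethyltrideca-3,7,11-trien-1-yl]-3,4-dimethyl-4-[(triethylsilyl)oxy]cyclohexan-1-one
Product: 25 (2R,3R,4S)-2-{3-[(tert-butyldimethylsilyl)oxy]propyl}-3-[(3E,5R,7E)-5-[(tert-butyldimethylsilyl)oxy]-4,8,12-trimethyltrideca-3,7,11-trien-1-yl]-3,4-dimethyl-1-(prop-1-en-2-yl)-4-[(triethylsilyl)oxy]cyclohexan-1-ol (C1 epimers; this centre is lost in step 13)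
Conditions: CH2=C(CH3)MgBr (4 equiv), anhydrous CeCl3 (4 equiv), THF, −78 → −20 °C
Reagents that add atoms: isopropenylmagnesium bromide (CC(=C)[Mg]Br)
Why: 1,2-Addition of an organocerium reagent (Imamoto conditions), which suppresses enolisation of the hindered α-branched ketone and so preserves the adjacent stereocentre.

**Step 13**
Reactants: 25 (2R,3R,4S)-2-{3-[(tert-butyldimethylsilyl)oxy]propyl}-3-[(3E,5R,7E)-5-[(tert-butyldimethylsilyl)oxy]-4,8,12-trimethyltrideca-3,7,11-trien-1-yl]-3,4-dimethyl-1-(prop-1-en-2-yl)-4-[(triethylsilyl)oxy]cyclohexan-1-ol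
Product: 26 (2Z)-2-{(2S,3R,4S)-2-{3-[(tert-butyldimethylsilyl)oxy]propyl}-3-[(3E,5R,7E)-5-[(tert-butyldimethylsilyl)oxy]-4,8,12-trimethyltrideca-3,7,11-trien-1-yl]-3,4-dimethyl-4-[(triethylsilyl)oxy]cyclohexylidene}propanal
Conditions: pyridinium chlorochromate [C5H5NH][CrO3Cl] (3 equiv), Celite, CH2Cl2, 25 °C; (E)-isomer separated and re-equilibrated (I2 cat., PhH)
Reagents that add atoms: pyridinium chlorochromate ([O-][Cr](=O)(=O)Cl.c1cc[nH+]cc1)
Why: Babler–Dauben oxidative transposition: the tertiary allylic chromate ester undergoes a [3,3] shift and the resulting primary chromate is oxidised to the enal, with the (Z)-isomer expected to predominate only modestly because the CH2O terminus (later the flat formyl group) rather than the methyl group sits next to the substituted ring carbon.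

**Step 14**
Reactants: 26 (2Z)-2-{(2S,3R,4S)-2-{3-[(tert-butyldimethylsilyl)oxy]propyl}-3-[(3E,5R,7E)-5-[(tert-butyldimethylsilyl)oxy]-4,8,12-trimethyltrideca-3,7,11-trien-1-yl]-3,4-dimethyl-4-[(triethylsilyl)oxy]cyclohexylidene}propanal
Product: 27 (2Z)-2-{(2S,3R,4S)-4-hydroxy-3-[(3E,5R,7E)-5-hydroxy-4,8,12-trimethyltrideca-3,7,11-trien-1-yl]-2-(3-hydroxypropyl)-3,4-dimethylcyclohexylidene}propanal
Conditions: HF·pyridine, pyridine, THF, 0 → 25 °C
Reagents that add atoms: none
Why: Buffered fluoride-mediated global desilylation removes the two TBS ethers and the TES ether without isomerising the enal or ionising the allylic and tertiary alcohols.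

**Step 15**
Reactants: 27 (2Z)-2-{(2S,3R,4S)-4-hydroxy-3-[(3E,5R,7E)-5-hydroxy-4,8,12-trimethyltrideca-3,7,11-trien-1-yl]-2-(3-hydroxypropyl)-3,4-dimethylcyclohexylidene}propanal; 28 octadecanoyl chloride
Product: 29 3-[(1S,2R,3S,6Z)-3-hydroxy-2-[(3E,5R,7E)-5-hydroxy-4,8,12-trimethyltrideca-3,7,11-trien-1-yl]-2,3-dimethyl-6-(1-oxopropan-2-ylidene)cyclohexyl]propyl octadecanoate (CNP0187319.2)
Conditions: 28 (1.05 equiv), 2,4,6-collidine, CH2Cl2, −78 → −30 °C
Reagents that add atoms: none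
Why: Kinetically controlled acylation with a weak hindered base esterifies the unhindered primary alcohol much faster than the flanked secondary allylic alcohol or the tertiary alcohol.

**Compound list**
1 | (5E)-6,10-dimethylundeca-5,9-dien-2-one (geranylacetone) | CC(=O)CC/C=C(\C)CCC=C(C)C | starting material
2 | (3R,5E)-6,10-dimethyl-3-[(phenylamino)oxy]undeca-5,9-dien-2-one | CC(=O)[C@H](ONc1ccccc1)C/C=C(\C)CCC=C(C)C | intermediate (not isolated)
3 | (3R,5E)-3-hydroxy-6,10-dimethylundeca-5,9-dien-2-one | CC(=O)[C@H](O)C/C=C(\C)CCC=C(C)C | intermediate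
4 | (3R,5E)-3-[(tert-butyldimethylsilyl)oxy]-6,10-dimethylundeca-5,9-dien-2-one | CC(=O)[C@H](O[Si](C)(C)C(C)(C)C)C/C=C(\C)CCC=C(C)C | intermediate
5 | diethyl (3R,5E)-3-[(tert-butyldimethylsilyl)oxy]-6,10-dimethylundeca-1,5,9-trien-2-yl phosphate | C=C(OP(=O)(OCC)OCC)[C@H](O[Si](C)(C)C(C)(C)C)C/C=C(\C)CCC=C(C)C | intermediate (not isolated)
6 | (3R,5E)-3-[(tert-butyldimethylsilyl)oxy]-6,10-dimethylundeca-5,9-dien-1-yne | C#C[C@H](O[Si](C)(C)C(C)(C)C)C/C=C(\C)CCC=C(C)C | intermediate
7 | [(1E,3R,5E)-3-[(tert-butyldimethylsilyl)oxy]-2,6,10-trimethylundeca-1,5,9-trien-1-yl]dimethylalumane | C[Al](C)/C=C(\C)[C@H](O[Si](C)(C)C(C)(C)C)C/C=C(\C)CCC=C(C)C | intermediate (not isolated)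
8 | (1E,3R,5E)-3-[(tert-butyldimethylsilyl)oxy]-1-iodo-2,6,10-trimethylundeca-1,5,9-triene | I/C=C(\C)[C@H](O[Si](C)(C)C(C)(C)C)C/C=C(\C)CCC=C(C)C | intermediate
9 | 4-[(tert-butyldimethylsilyl)oxy]butanal | CC(C)(C)[Si](C)(C)OCCCC=O | starting material
10 | nitromethane | C[N+](=O)[O-] | starting material
11 | 5-[(tert-butyldimethylsilyl)oxy]-1-nitropentan-2-ol (racemic) | CC(C)(C)[Si](C)(C)OCCCC(O)C[N+](=O)[O-] | intermediate (not isolated)
12 | 5-[(tert-butyldimethylsilyl)oxy]-1-nitropentan-2-yl methanesulfonate (racemic) | CC(C)(C)[Si](C)(C)OCCCC(OS(C)(=O)=O)C[N+](=O)[O-] | intermediate (not isolated)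
13 | tert-butyldimethylsilyl (4E)-5-nitropent-4-en-1-yl ether | CC(C)(C)[Si](C)(C)OCCC/C=C/[N+](=O)[O-] | intermediate
14 | propanal | CCC=O | starting material
15 | (2R,3R)-6-[(tert-butyldimethylsilyl)oxy]-2-methyl-3-(nitromethyl)hexanal | CC(C)(C)[Si](C)(C)OCCC[C@H]([C@@H](C)C=O)C[N+](=O)[O-] | intermediate
16 | but-3-en-2-one | CC(=O)C=C | starting material
17 | (2R,3R)-3-{3-[(tert-butyldimethylsilyl)oxy]propyl}-2-methyl-4-nitro-7-oxooctanal (C4 epimers) | CC(C)(C)[Si](C)(C)OCCC[C@H]([C@@H](C)C=O)C(CCC(C)=O)[N+](=O)[O-] | intermediate (not isolated)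
18 | (1R,2S,5R,6R)-6-{3-[(tert-butyldimethylsilyl)oxy]propyl}-2-hydroxy-1,2-dimethyl-5-nitrocyclohexane-1-carbaldehyde | CC(C)(C)[Si](C)(C)OCCC[C@H]1[C@H]([N+](=O)[O-])CC[C@](C)(O)[C@]1(C)C=O | intermediate
19 | (1R,2S,5R,6R)-6-{3-[(tert-butyldimethylsilyl)oxy]propyl}-1,2-dimethyl-5-nitro-2-[(triethylsilyl)oxy]cyclohexane-1-carbaldehyde | CC(C)(C)[Si](C)(C)OCCC[C@H]1[C@H]([N+](=O)[O-])CC[C@](C)(O[Si](CC)(CC)CC)[C@]1(C)C=O | intermediate
20 | tert-butyl(3-{(1R,2R,3S,6R)-2-ethenyl-2,3-dimethyl-6-nitro-3-[(triethylsilyl)oxy]cyclohexyl}propoxy)dimethylsilane | CC(C)(C)[Si](C)(C)OCCC[C@H]1[C@H]([N+](=O)[O-])CC[C@](C)(O[Si](CC)(CC)CC)[C@]1(C)C=C | intermediate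
21 | 9-(2-{(1R,2S,5R,6R)-6-{3-[(tert-butyldimethylsilyl)oxy]propyl}-1,2-dimethyl-5-nitro-2-[(triethylsilyl)oxy]cyclohexyl}ethyl)-9-borabicyclo[3.3.1]nonane | CC(C)(C)[Si](C)(C)OCCC[C@H]1[C@H]([N+](=O)[O-])CC[C@](C)(O[Si](CC)(CC)CC)[C@]1(C)CCB1C2CCCC1CCC2 | intermediate (not isolated)
22 | tert-butyl{[(3E,5R,7E)-1-{(1R,2S,5R,6R)-6-{3-[(tert-butyldimethylsilyl)oxy]propyl}-1,2-dimethyl-5-nitro-2-[(triethylsilyl)oxy]cyclohexyl}-4,8,12-trimethyltrideca-3,7,11-trien-5-yl]oxy}dimethylsilane | CC(C)(C)[Si](C)(C)OCCC[C@H]1[C@H]([N+](=O)[O-])CC[C@](C)(O[Si](CC)(CC)CC)[C@]1(C)CC/C=C(\C)[C@H](O[Si](C)(C)C(C)(C)C)C/C=C(\C)CCC=C(C)C | intermediate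
23 | sodium nitronate of 22 (aci-nitro salt at the nitro-bearing ring carbon) | CC(C)(C)[Si](C)(C)OCCC[C@H]1C(=[N+]([O-])[O-])CC[C@](C)(O[Si](CC)(CC)CC)[C@]1(C)CC/C=C(\C)[C@H](O[Si](C)(C)C(C)(C)C)C/C=C(\C)CCC=C(C)C.[Na+] | intermediate (not isolated)
24 | (2R,3R,4S)-2-{3-[(tert-butyldimethylsilyl)oxy]propyl}-3-[(3E,5R,7E)-5-[(tert-butyldimethylsilyl)oxy]-4,8,12-trimethyltrideca-3,7,11-trien-1-yl]-3,4-dimethyl-4-[(triethylsilyl)oxy]cyclohexan-1-one | CC(C)(C)[Si](C)(C)OCCC[C@H]1C(=O)CC[C@](C)(O[Si](CC)(CC)CC)[C@]1(C)CC/C=C(\C)[C@H](O[Si](C)(C)C(C)(C)C)C/C=C(\C)CCC=C(C)C | intermediate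
25 | (2R,3R,4S)-2-{3-[(tert-butyldimethylsilyl)oxy]propyl}-3-[(3E,5R,7E)-5-[(tert-butyldimethylsilyl)oxy]-4,8,12-trimethyltrideca-3,7,11-trien-1-yl]-3,4-dimethyl-1-(prop-1-en-2-yl)-4-[(triethylsilyl)oxy]cyclohexan-1-ol (C1 epimers) | CC(C)(C)[Si](C)(C)OCCC[C@H]1C(O)(C(C)=C)CC[C@](C)(O[Si](CC)(CC)CC)[C@]1(C)CC/C=C(\C)[C@H](O[Si](C)(C)C(C)(C)C)C/C=C(\C)CCC=C(C)C | intermediate
26 | (2Z)-2-{(2S,3R,4S)-2-{3-[(tert-butyldimethylsilyl)oxy]propyl}-3-[(3E,5R,7E)-5-[(tert-butyldimethylsilyl)oxy]-4,8,12-trimethyltrideca-3,7,11-trien-1-yl]-3,4-dimethyl-4-[(triethylsilyl)oxy]cyclohexylidene}propanal | CC(C)(C)[Si](C)(C)OCCC[C@H]1/C(=C(/C)C=O)CC[C@](C)(O[Si](CC)(CC)CC)[C@]1(C)CC/C=C(\C)[C@H](O[Si](C)(C)C(C)(C)C)C/C=C(\C)CCC=C(C)C | intermediate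
27 | (2Z)-2-{(2S,3R,4S)-4-hydroxy-3-[(3E,5R,7E)-5-hydroxy-4,8,12-trimethyltrideca-3,7,11-trien-1-yl]-2-(3-hydroxypropyl)-3,4-dimethylcyclohexylidene}propanal | OCCC[C@H]1/C(=C(/C)C=O)CC[C@](C)(O)[C@]1(C)CC/C=C(\C)[C@H](O)C/C=C(\C)CCC=C(C)C | intermediate
28 | octadecanoyl chloride (stearoyl chloride) | CCCCCCCCCCCCCCCCCC(=O)Cl | starting material
29 | 3-[(1S,2R,3S,6Z)-3-hydroxy-2-[(3E,5R,7E)-5-hydroxy-4,8,12-trimethyltrideca-3,7,11-trien-1-yl]-2,3-dimethyl-6-(1-oxopropan-2-ylidene)cyclohexyl]propyl octadecanoate | CCCCCCCCCCCCCCCCCC(=O)OCCC[C@H]1/C(=C(/C)C=O)CC[C@](C)(O)[C@]1(C)CC/C=C(\C)[C@H](O)C/C=C(\C)CCC=C(C)C | target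

**Step count and risks**
Total: 15 steps. Longest linear sequence: 11 steps (9 → 29, steps 5–15); the side-chain fragment 8 takes 4 steps (steps 1–4) and joins in step 10.

Three steps most likely to fail:

Step 3 (methyl ketone to alkyne). The second deprotonation can occur at the silyloxy-bearing CH instead of the vinylic CH2, giving an allene or eroding the stereocentre. The fallback avoids the alkyne: from 4, a boron–Wittig olefination with lithiated bis(pinacolato)borylmethane [CH2(Bpin)2, lithium 2,2,6,6-tetramethylpiperidide, THF, 0 °C, then 4 at −78 → 25 °C] gives the (E)-alkenyl boronate F1 with boron trans to the bulky silyloxy-bearing substituent. Iododeboronation with retention (NaOH, I2, THF/H2O, 0 °C) then returns to the route at 8, so step 4 is also bypassed.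

Step 7 (proposed amine-catalysed enolexo aldol). The ketone may act as the donor towards the aldehyde instead, or the α-branched aldehyde may fail to form the enamine. The fallback uses only known reactions and fixes the nucleophile beforehand: from 15, acetalisation (TMSOMe, TMSOTf cat., CH2Cl2, −78 °C) gives the dimethyl acetal F2. Elimination (TMSOTf, iPr2NEt, CH2Cl2, −20 → 25 °C, aqueous NaHCO3 work-up) gives the methyl enol ether F3. Et3N-catalysed nitro-Michael addition to 16 gives the nitro ketone F4. A Lewis acid-mediated intramolecular Mukaiyama-type addition of the enol ether to the ketone (TiCl4, CH2Cl2, −78 °C, aqueous work-up) closes the ring through the same chair arrangement and returns to the route at 18.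

Step 13 (oxidative transposition). The hindered tertiary chromate may dehydrate, and the (Z)/(E) ratio of the tetrasubstituted enal is only a prediction. The fallback replaces steps 12 and 13: from 24, a Horner–Wadsworth–Emmons reaction with diethyl (1-cyanoethyl)phosphonate (NaH, THF, 0 → 60 °C) gives the unsaturated nitrile F5, in which the small linear cyano group should prefer the side of the substituted ring carbon; the isomers are separated at this stage. Reduction with iBu2AlH (toluene, −78 °C) and hydrolysis of the aldimine returns to the route at 26.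

**Further compounds**
F1 | step 3 | 2-[(1E,3R,5E)-3-[(tert-butyldimethylsilyl)oxy]-2,6,10-trimethylundeca-1,5,9-trien-1-yl]-4,4,5,5-tetramethyl-1,3,2-dioxaborolane | CC1(C)OB(/C=C(\C)[C@H](O[Si](C)(C)C(C)(C)C)C/C=C(\C)CCC=C(C)C)OC1(C)C
F2 | step 7 | tert-butyl{[(4R,5R)-6,6-dimethoxy-5-methyl-4-(nitromethyl)hexyl]oxy}dimethylsilane | CC(C)(C)[Si](C)(C)OCCC[C@H]([C@@H](C)C(OC)OC)C[N+](=O)[O-]
F3 | step 7 | tert-butyl{[(4R)-6-methoxy-5-methyl-4-(nitromethyl)hex-5-en-1-yl]oxy}dimethylsilane (E/Z mixture) | CC(C)(C)[Si](C)(C)OCCC[C@H](C(C)=COC)C[N+](=O)[O-]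
F4 | step 7 | (6R)-9-[(tert-butyldimethylsilyl)oxy]-6-(1-methoxyprop-1-en-2-yl)-5-nitrononan-2-one (C5 epimers) | CC(C)(C)[Si](C)(C)OCCC[C@H](C(C)=COC)C(CCC(C)=O)[N+](=O)[O-]
F5 | step 13 | (2Z)-2-{(2S,3R,4S)-2-{3-[(tert-butyldimethylsilyl)oxy]propyl}-3-[(3E,5R,7E)-5-[(tert-butyldimethylsilyl)oxy]-4,8,12-trimethyltrideca-3,7,11-trien-1-yl]-3,4-dimethyl-4-[(triethylsilyl)oxy]cyclohexylidene}propanenitrile | CC(C)(C)[Si](C)(C)OCCC[C@H]1/C(=C(/C)C#N)CC[C@](C)(O[Si](CC)(CC)CC)[C@]1(C)CC/C=C(\C)[C@H](O[Si](C)(C)C(C)(C)C)C/C=C(\C)CCC=C(C)C
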